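Everything rests on building ring A last. Its catechol pattern, oxygen on the adjacent carbons C3 and C4 and the side chain on C1, is cut at C1–C2 and C5–C6: C2–C5 with both oxygens come from a symmetric 2,3-bis(silyloxy)butadiene, C1 and C6 from the triple bond of an ynone whose carbonyl carbon is C7. One thermal Diels–Alder reaction, followed in the same pot by DDQ dehydrogenation, thus delivers the silyl-masked catechol ketone in one operation. The precursor is an (R)-configured terminal ynone carrying the ring B aryl ether on C8 and a silyloxy group on C9, made from L-glycerate by Mitsunobu inversion; chelate-controlled reduction of C7 and one fluoride step complete the target.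

Key step: step 8

Remark: locants follow neolignan usage (ring A = catechol ring C1–C6, C7 = benzylic carbinol carbon, C8 = aryloxy carbon, C9 = CH2OH carbon, ring B = guaiacyl ether ring); the L-glycerate unit is bought as its acetonide methyl ester, which has the (S) configuration of glyceric acid from L-serine, and Zn(BH4)2 is used as a pre-made ether solution.
Abbreviations: TBS = tert-butyldimethylsilyl; ArB–O = 4-[3-(TBS-oxy)propyl]-2-methoxyphenoxy (ring B with its silylated side chain).

Step 1
Reactants: 1 methyl (S)-2,2-dimethyl-1,3-dioxolane-4-carboxylate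
Product: 2 methyl (S)-2,3-dihydroxypropanoate
Conditions: Dowex 50W-X8 (H+ form), MeOH, rt
Reagents that add atoms: none
Why: Acid-catalysed acetal exchange (transketalisation to methanol) should free the 1,2-diol while the methyl ester cannot change in methanol and no bond to the stereocentre is broken, so the (S) configuration is retained.

Step 2
Reactants: 2 methyl (S)-2,3-dihydroxypropanoate
Product: 3 methyl (S)-2-hydroxy-3-(TBS-oxy)propanoate
Conditions: TBSCl (1.05 equiv), imidazole, CH2Cl2, 0 °C
Reagents that add atoms: tert-butyldimethylsilyl chloride, CC(C)(C)[Si](C)(C)Cl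
Why: Silyl ether formation with the bulky chlorosilane should be selective for the primary hydroxyl (the future C9 oxygen), the secondary hydroxyl being more hindered and less nucleophilic next to the ester.

Step 3
Reactants: 4 dihydroconiferyl alcohol [4-(3-hydroxypropyl)-2-methoxyphenol]
Product: 5 4-[3-(TBS-oxy)propyl]-2-methoxyphenol
Conditions: TBSCl (1.05 equiv), imidazole, CH2Cl2, 0 °C
Reagents that add atoms: tert-butyldimethylsilyl chloride, CC(C)(C)[Si](C)(C)Cl
Why: Silyl ether formation should occur selectively at the unhindered primary alcohol, because the neutral guaiacol hydroxyl is a weaker nucleophile toward the N-silylimidazolium ion, is flanked by the methoxy group and is hydrogen-bonded to it.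

Step 4
Reactants: 3 methyl (S)-2-hydroxy-3-(TBS-oxy)propanoate; 5 4-[3-(TBS-oxy)propyl]-2-methoxyphenol
Product: 6 methyl (R)-2-(ArB–O)-3-(TBS-oxy)propanoate
Conditions: PPh3, DIAD, THF, 0 °C → rt
Reagents that add atoms: none
Why: In this Mitsunobu etherification the phenol protonates the betaine and then displaces the oxyphosphonium group of the α-hydroxy ester by an SN2 attack that the adjacent ester accelerates, so C8 should be inverted cleanly from (S) to (R).

Step 5
Reactants: 6 methyl (R)-2-(ArB–O)-3-(TBS-oxy)propanoate
Product: 7 (R)-N-methoxy-N-methyl-2-(ArB–O)-3-(TBS-oxy)propanamide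
Conditions: MeNH(OMe)·HCl, AlMe3, CH2Cl2, 0 °C → rt; aq. HCl work-up
Reagents that add atoms: N,O-dimethylhydroxylamine hydrochloride, CNOC.Cl
Why: Weinreb amide formation by aminolysis of the ester with the chloro(methyl)aluminium amide made in situ is a Lewis-acid-mediated acyl substitution without strong base, so the acidic C8 hydrogen and the C9 silyloxy group should be left untouched and the (R) configuration retained.

Step 6
Reactants: 7 (R)-N-methoxy-N-methyl-2-(ArB–O)-3-(TBS-oxy)propanamide; 8 ethynylmagnesium bromide (HC≡CMgBr)
Product: 9 (R)-4-(ArB–O)-5-(TBS-oxy)pent-1-yn-3-one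
Conditions: HC≡CMgBr (0.5 M in THF, 2.5 equiv), THF, −20 → 0 °C; poured into cold aq. NaHSO4
Reagents that add atoms: none
Why: In this Weinreb ketone synthesis the acetylide adds once to give a five-membered magnesium chelate that should neither collapse nor enolise before the quench, and the inverse acidic quench protonates the released N,O-dimethylhydroxylamine so that it cannot add to the new ynone.

Step 7
Reactants: 10 butane-2,3-dione
Product: 11 2,3-bis(TBS-oxy)buta-1,3-diene
Conditions: TBSOTf (2.2 equiv), Et3N, CH2Cl2, 0 °C → rt
Reagents that add atoms: tert-butyldimethylsilyl trifluoromethanesulfonate, CC(C)(C)[Si](C)(C)OS(=O)(=O)C(F)(F)F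
Why: Double enol silylation under soft-enolisation conditions, in which each carbonyl oxygen is silylated by the silyl triflate and triethylamine removes a proton from the adjacent methyl group, should convert the 1,2-diketone into the 2,3-bis(silyloxy)diene.

Step 8
Reactants: 9 (R)-4-(ArB–O)-5-(TBS-oxy)pent-1-yn-3-one; 11 2,3-bis(TBS-oxy)buta-1,3-diene
Product: 13 (R)-1-[3,4-bis(TBS-oxy)phenyl]-2-(ArB–O)-3-(TBS-oxy)propan-1-one, via cyclohexa-1,4-diene cycloadduct 12 (not isolated)
Conditions: 11 (1.5 equiv), BHT (cat.), toluene, 110 °C, sealed tube; then DDQ (1.6 equiv), 0 °C → rt, same flask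
Reagents that add atoms: none
Why: The donor-substituted diene 11 and the ynone 9, whose triple bond is activated by the C7 carbonyl, should unite in a thermal, concerted, suprafacial normal-demand [4+2] cycloaddition that joins alkyne carbons C1 and C6 to the diene termini C2 and C5, after which the doubly allylic ring of 12 gives up a hydride and a proton to DDQ and becomes aromatic. The closest known reaction type is the Diels–Alder reaction of 2,3-bis(silyloxy)butadienes with acetylenic ketones and esters followed by dehydrogenation to catechol bis(silyl ethers). Ring A is closed by an intermolecular two-bond annulation in which C1–C2 and C5–C6 form in the same step, not by cyclisation of a preformed chain. No new stereocentre is created, and the existing one at C8 should survive because neither hot toluene nor DDQ provides a base able to enolise the C7 ketone or expel the C9 silyloxy group. Regiocontrol is not required, since the constitutionally symmetric diene places its two silyloxy groups on C3 and C4 whichever way it adds. The selectivity that is required is chemoselective dehydrogenation, secured by the far higher hydride-donor ability of the bis(silyl enol ether) ring of 12 compared with the benzylic CH2 of ring B, with DDQ dosed only for 12 and the surplus diene.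

Step 9
Reactants: 13 (R)-1-[3,4-bis(TBS-oxy)phenyl]-2-(ArB–O)-3-(TBS-oxy)propan-1-one
Product: 14 (1S,2R)-1-[3,4-bis(TBS-oxy)phenyl]-2-(ArB–O)-3-(TBS-oxy)propan-1-ol
Conditions: Zn(BH4)2 (Et2O solution), Et2O, −40 → 0 °C; aq. NH4Cl
Reagents that add atoms: none
Why: In this chelation-controlled (Cram-chelate) hydride reduction zinc should bridge the C7 carbonyl oxygen and the C8 aryloxy oxygen (helped by the neighbouring ring B methoxy group, while the C9 silyl ether does not coordinate), so that hydride enters C7 from the face of the C8 hydrogen and gives the anti, erythro (7S) carbinol next to the (8R) centre.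

Step 10
Reactants: 14 (1S,2R)-1-[3,4-bis(TBS-oxy)phenyl]-2-(ArB–O)-3-(TBS-oxy)propan-1-ol
Product: 15 (1S,2R)-1-(3,4-dihydroxyphenyl)-2-[4-(3-hydroxypropyl)-2-methoxyphenoxy]propane-1,3-diol, the (7S,8R) target
Conditions: TBAF, AcOH (1:1, excess), THF, 0 °C → rt, argon
Reagents that add atoms: none
Why: Fluoride-induced desilylation, driven by the strong Si–F bond, should cleave the two aryl and two primary alkyl silyl ethers in one operation, and the acetic acid buffer keeps the phenols protonated so that neither aerial oxidation of the catechol nor quinone-methide formation at the C7 carbinol disturbs the two stereocentres.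

Compound list
1 | methyl (S)-2,2-dimethyl-1,3-dioxolane-4-carboxylate | CC1(C)O[C@@H](CO1)C(=O)OC | starting material
2 | methyl (S)-2,3-dihydroxypropanoate | O[C@@H](CO)C(=O)OC | intermediate
3 | methyl (S)-3-[(tert-butyldimethylsilyl)oxy]-2-hydroxypropanoate | O[C@@H](CO[Si](C)(C)C(C)(C)C)C(=O)OC | intermediate
4 | dihydroconiferyl alcohol, 4-(3-hydroxypropyl)-2-methoxyphenol | COc1cc(CCCO)ccc1O | starting material
5 | 4-[3-[(tert-butyldimethylsilyl)oxy]propyl]-2-methoxyphenol | COc1cc(CCCO[Si](C)(C)C(C)(C)C)ccc1O | intermediate
6 | methyl (2R)-3-[(tert-butyldimethylsilyl)oxy]-2-[4-[3-[(tert-butyldimethylsilyl)oxy]propyl]-2-methoxyphenoxy]propanoate | COc1cc(CCCO[Si](C)(C)C(C)(C)C)ccc1O[C@H](CO[Si](C)(C)C(C)(C)C)C(=O)OC | intermediate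
7 | (2R)-3-[(tert-butyldimethylsilyl)oxy]-2-[4-[3-[(tert-butyldimethylsilyl)oxy]propyl]-2-methoxyphenoxy]-N-methoxy-N-methylpropanamide | COc1cc(CCCO[Si](C)(C)C(C)(C)C)ccc1O[C@H](CO[Si](C)(C)C(C)(C)C)C(=O)N(C)OC | intermediate
8 | ethynylmagnesium bromide (HC≡CMgBr) | C#C[Mg]Br | starting material
9 | (4R)-5-[(tert-butyldimethylsilyl)oxy]-4-[4-[3-[(tert-butyldimethylsilyl)oxy]propyl]-2-methoxyphenoxy]pent-1-yn-3-one | COc1cc(CCCO[Si](C)(C)C(C)(C)C)ccc1O[C@H](CO[Si](C)(C)C(C)(C)C)C(=O)C#C | intermediate
10 | butane-2,3-dione | CC(=O)C(C)=O | starting material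
11 | 2,3-bis[(tert-butyldimethylsilyl)oxy]buta-1,3-diene | C=C(O[Si](C)(C)C(C)(C)C)C(=C)O[Si](C)(C)C(C)(C)C | intermediate
12 | (2R)-1-[4,5-bis[(tert-butyldimethylsilyl)oxy]cyclohexa-1,4-dien-1-yl]-3-[(tert-butyldimethylsilyl)oxy]-2-[4-[3-[(tert-butyldimethylsilyl)oxy]propyl]-2-methoxyphenoxy]propan-1-one (cycloadduct, not isolated) | COc1cc(CCCO[Si](C)(C)C(C)(C)C)ccc1O[C@H](CO[Si](C)(C)C(C)(C)C)C(=O)C1=CCC(O[Si](C)(C)C(C)(C)C)=C(O[Si](C)(C)C(C)(C)C)C1 | intermediate
13 | (2R)-1-[3,4-bis[(tert-butyldimethylsilyl)oxy]phenyl]-3-[(tert-butyldimethylsilyl)oxy]-2-[4-[3-[(tert-butyldimethylsilyl)oxy]propyl]-2-methoxyphenoxy]propan-1-one | COc1cc(CCCO[Si](C)(C)C(C)(C)C)ccc1O[C@H](CO[Si](C)(C)C(C)(C)C)C(=O)c1ccc(O[Si](C)(C)C(C)(C)C)c(O[Si](C)(C)C(C)(C)C)c1 | intermediate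
14 | (1S,2R)-1-[3,4-bis[(tert-butyldimethylsilyl)oxy]phenyl]-3-[(tert-butyldimethylsilyl)oxy]-2-[4-[3-[(tert-butyldimethylsilyl)oxy]propyl]-2-methoxyphenoxy]propan-1-ol | COc1cc(CCCO[Si](C)(C)C(C)(C)C)ccc1O[C@H](CO[Si](C)(C)C(C)(C)C)[C@@H](O)c1ccc(O[Si](C)(C)C(C)(C)C)c(O[Si](C)(C)C(C)(C)C)c1 | intermediate
15 | (1S,2R)-1-(3,4-dihydroxyphenyl)-2-[4-(3-hydroxypropyl)-2-methoxyphenoxy]propane-1,3-diol, (7S,8R), erythro | COc1cc(CCCO)ccc1O[C@H](CO)[C@@H](O)c1ccc(O)c(O)c1 | target

Total step count: 10
Longest linear sequence: 8 steps (steps 1, 2, 4, 5, 6, 8, 9, 10)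

Steps most likely to fail

Step 8. The cycloaddition may be too slow at temperatures the ynone tolerates, so that ynone polymerisation, thermal enolisation at C8 or over-oxidation during a prolonged DDQ stage outruns ring formation. The fallback gives up the cycloaddition and forms the C1–C7 bond with a ready-made ring A nucleophile. It sets out from Weinreb amide 7. Commercial 4-bromobenzene-1,2-diol F1 is bis-silylated (TBSCl, imidazole, DMF, rt) to 4-bromo-1,2-bis(TBS-oxy)benzene F2. Bromine–lithium exchange (n-BuLi, THF, −78 °C) gives [3,4-bis(TBS-oxy)phenyl]lithium F3, which has no silyloxy group ortho to lithium and so should not undergo silyl migration. Amide 7 is added at −78 °C and the chelated adduct is quenched with aq. NH4Cl, which should give aryl ketone 13, where the route is rejoined.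

Step 9. Facial selectivity may be poor if the zinc chelate is incomplete, the aryl ether oxygen being a weak donor, so that open-chain polar Felkin–Anh delivery competes and the erythro preference erodes. The fallback replaces substrate control by catalyst control. It sets out from ketone 13 and uses (S)-2-methyl-CBS-oxazaborolidine with BH3·SMe2 in THF at −20 °C. With the ring A aryl group as the large carbonyl substituent, the catalyst model predicts the (7S) carbinol, and the route is rejoined at 14. This fallback makes no compound outside the list (entry F0).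

Step 6. The liberated N,O-dimethylhydroxylamine may add to the terminal ynone in a conjugate fashion during the quench, or C8 may lose its configuration while excess acetylide is present. The fallback builds the ynone by oxidation with no amine present. It sets out from Weinreb amide 7, which i-Bu2AlH (THF, −78 °C) should reduce to (R)-2-(ArB–O)-3-(TBS-oxy)propanal F4, used crude and cold. Ethynylmagnesium bromide 8 is added at −78 °C to give (3RS,4R)-4-(ArB–O)-5-(TBS-oxy)pent-1-yn-3-ol F5, whose C3 epimers are immaterial. Dess–Martin periodinane (NaHCO3, CH2Cl2, 0 °C) then oxidises it under neutral conditions to ynone 9, where the route is rejoined.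

Further compounds
F1 | step 8 | 4-bromobenzene-1,2-diol | Oc1ccc(Br)cc1O
F2 | step 8 | 4-bromo-1,2-bis[(tert-butyldimethylsilyl)oxy]benzene | CC(C)(C)[Si](C)(C)Oc1ccc(Br)cc1O[Si](C)(C)C(C)(C)C
F3 | step 8 | [3,4-bis[(tert-butyldimethylsilyl)oxy]phenyl]lithium | [Li]c1ccc(O[Si](C)(C)C(C)(C)C)c(O[Si](C)(C)C(C)(C)C)c1
F0 | step 9 | none | none
F4 | step 6 | (2R)-3-[(tert-butyldimethylsilyl)oxy]-2-[4-[3-[(tert-butyldimethylsilyl)oxy]propyl]-2-methoxyphenoxy]propanal | COc1cc(CCCO[Si](C)(C)C(C)(C)C)ccc1O[C@H](CO[Si](C)(C)C(C)(C)C)C=O
F5 | step 6 | (3RS,4R)-5-[(tert-butyldimethylsilyl)oxy]-4-[4-[3-[(tert-butyldimethylsilyl)oxy]propyl]-2-methoxyphenoxy]pent-1-yn-3-ol | COc1cc(CCCO[Si](C)(C)C(C)(C)C)ccc1O[C@H](CO[Si](C)(C)C(C)(C)C)C(O)C#C
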